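**Retrosynthetic overview**
- The target is the mono(2-bromophenyl) ether of tetrabromocatechol. The one strategic bond is the C–O bond between ring B and a catechol oxygen of ring A.
- That bond is cut into an aryl group carried on boron and an electrophilic quinone oxygen: o-bromanil plus (2-bromophenyl)boronic acid, joined by redox-neutral copper catalysis.
- o-Bromanil comes from oxidation of commercial tetrabromocatechol. All five C–Br bonds are bought in, because late bromination would not spare the para position of ring B.
- No ring is formed. Rings A and B are both purchased as arenes, and ring A is only dearomatised (step 1) and rearomatised (step 2).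

Assumption: the target has no stereocentre and its diaryl ether axes rotate freely, so it is achiral. There is no enantiomer to select, and no SMILES carries a stereodescriptor.

**Step 1**
Reactants: 1 3,4,5,6-tetrabromobenzene-1,2-diol (tetrabromocatechol)
Product: 2 3,4,5,6-tetrabromocyclohexa-3,5-diene-1,2-dione (o-bromanil)
Conditions: HNO3 (65 %, 3 equiv), AcOH, 20 °C, 20 min; ice-water, filter, dry in vacuo, recrystallise (CH2Cl2/cyclohexane)
Reagents that add atoms: none
Why: This is the classical nitric acid oxidation of a perhalocatechol to the o-quinone (two electrons, two protons), which should work because no C–H site is open to nitration, the C–Br bonds survive brief HNO3/AcOH contact, the red water-insoluble quinone precipitates on quenching, and no stereocentre is involved.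

**Step 2**
Reactants: 2 3,4,5,6-tetrabromocyclohexa-3,5-diene-1,2-dione (o-bromanil); 3 (2-bromophenyl)boronic acid
Product: 6 3,4,5,6-tetrabromo-2-(2-bromophenoxy)phenol, via arylcopper catecholate 4 (not isolated), via borate half-ester 5 (not isolated)
Conditions: CuOAc (10 mol %), 1,10-phenanthroline (11 mol %), 4 Å MS, CH2Cl2/MeCN 4:1, N2, 25 °C; 2 added over 6 h to 3 (1.4 equiv), then 12 h; 1 M HCl work-up
Reagents that add atoms: none
Why: Proposed new method: a redox-neutral, copper-catalysed reductive O-arylation of an o-quinone, in which acetate-assisted boron-to-copper transmetalation of 3 gives a phenanthroline-bound monovalent arylcopper, the strongly oxidising and chelating quinone 2 adds oxidatively to it to give the trivalent copper species 4, C–O reductive elimination (driven by rearomatisation of ring A, with no second aryl or other ligand on copper to compete) forms the diaryl ether, and the resulting monovalent copper phenolate hands its phenolate to the boron of the next molecule of 3 to give 5 and restart the cycle, so that 2 is both the oxygen source and the only oxidant, a second arylation stops once 2 is consumed, the five C–Br bonds are untouched at 25 °C, and no stereocentre is created; the closest known reaction types are the Chan–Lam–Evans O-arylation of phenols, the copper-catalysed addition of arylboronic acids to azodicarboxylates, the chloranil-triggered reductive elimination of organocopper amides, and the oxidative addition of o-quinones to low-valent metals.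

**Compound list**
1 | 3,4,5,6-tetrabromobenzene-1,2-diol (tetrabromocatechol) | Oc1c(O)c(Br)c(Br)c(Br)c1Br | starting material
2 | 3,4,5,6-tetrabromocyclohexa-3,5-diene-1,2-dione (o-bromanil) | O=C1C(=O)C(Br)=C(Br)C(Br)=C1Br | intermediate
3 | (2-bromophenyl)boronic acid | OB(O)c1ccccc1Br | starting material
4 | (2-bromophenyl)(3,4,5,6-tetrabromocatecholato)(1,10-phenanthroline)copper, trivalent copper | Brc1ccccc1[Cu]1Oc2c(Br)c(Br)c(Br)c(Br)c2O1.c1cnc2c(c1)ccc1cccnc12 | intermediate
5 | 2,3,4,5-tetrabromo-6-(2-bromophenoxy)phenyl dihydrogen borate | OB(O)Oc1c(Br)c(Br)c(Br)c(Br)c1Oc1ccccc1Br | intermediate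
6 | 3,4,5,6-tetrabromo-2-(2-bromophenoxy)phenol | Oc1c(Br)c(Br)c(Br)c(Br)c1Oc1ccccc1Br | target

**Total step count:** 2. **Longest linear sequence:** 2. Compound 2 is also sold, which would leave one step, but 1 is the cheaper entry.

**Steps most likely to fail** (the route has only two steps, so both are given, most risky first)

**Step 2 (proposed new step).**
- Copper may rest as an inert divalent catecholate or semiquinonate.
- 2 may simply drive homocoupling of 3, giving 2,2'-dibromobiphenyl and returning 1.
- The ortho-bromo boronic acid may transmetalate slowly or protodeboronate.
- The arylcopper may attack a C–Br carbon of 2 instead of being oxidised.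
- Heat and base must be avoided with 6, because it could then close to a brominated dibenzodioxin.

Fallback (known chemistry, metal-free ligand coupling at trivalent iodine in place of copper catalysis): it sets out from 1 and comes back at 6. Compound 1 is mono-methylated (MeI 1.0 equiv, K2CO3 1.0 equiv, acetone, 40 °C, with the neutral dimethyl ether removed by base extraction) to give 2,3,4,5-tetrabromo-6-methoxyphenol F1. Separately, commercial 1-bromo-2-iodobenzene is oxidised with mCPBA and TsOH·H2O in MeCN and trapped with 1,3,5-trimethoxybenzene to give (2-bromophenyl)(2,4,6-trimethoxyphenyl)iodonium tosylate F2. F1 and F2 with K2CO3 in toluene at 60 °C transfer the electron-poorer 2-bromophenyl group selectively and give 1,2,3,4-tetrabromo-5-(2-bromophenoxy)-6-methoxybenzene F3. BBr3 in CH2Cl2 (−78 to 20 °C) then cleaves the methyl ether to 6.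

**Step 1.**
- Traces of acid, nitrogen oxides or water carried along with 2 could poison step 2.
- 2 can lose bromide by hydrolysis if the aqueous quench is prolonged.

Fallback (the oxidant is moved from the substrate to copper and air, so no free quinone is needed): it sets out from 1 and comes back at 4. Compound 1, Cu(OAc)2 (1 equiv) and 1,10-phenanthroline (1 equiv) in MeOH precipitate the divalent copper chelate (1,10-phenanthroline)(3,4,5,6-tetrabromocatecholato)copper F4. Stirred with 3 (2 equiv) and 4 Å MS in CH2Cl2 under dry air (Chan–Lam–Evans manifold), F4 takes up the aryl group and is oxidised by one electron to 4. Compound 4 then collapses to 6 as in step 2 after 1 M HCl work-up.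

**Further compounds**
F1 | step 2 | 2,3,4,5-tetrabromo-6-methoxyphenol | COc1c(O)c(Br)c(Br)c(Br)c1Br
F2 | step 2 | (2-bromophenyl)(2,4,6-trimethoxyphenyl)iodonium 4-methylbenzenesulfonate | COc1cc(OC)c([I+]c2ccccc2Br)c(OC)c1.Cc1ccc(cc1)S(=O)(=O)[O-]
F3 | step 2 | 1,2,3,4-tetrabromo-5-(2-bromophenoxy)-6-methoxybenzene | COc1c(Br)c(Br)c(Br)c(Br)c1Oc1ccccc1Br
F4 | step 1 | (1,10-phenanthroline)(3,4,5,6-tetrabromocatecholato)copper, divalent copper | Brc1c(Br)c(Br)c2O[Cu]Oc2c1Br.c1cnc2c(c1)ccc1cccnc12
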